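## Retrosynthetic overview

1. Rhoiptelol B ← deprotection (TBAF, then H2/Pd‑C) of a TBS/tri‑benzyl protected 2,6‑cis‑tetrahydropyran.
2. Tetrahydropyran ← Et3SiH/BF3 reduction (axial hydride, sets C2) of the aryl lactol made from an aryllithium and a δ‑lactone.
3. δ‑Lactone ← syn‑3,5‑diol ester (Narasaka–Prasad, sets C4) ← δ‑hydroxy‑β‑keto ester from a chelation‑controlled Mukaiyama aldol of Chan's diene with an α‑benzyloxy aldehyde (sets C6).
4. α‑Benzyloxy aldehyde ← (S)‑4‑hydroxyphenyllactic acid ← L‑lactate dehydrogenase reduction of achiral 4‑hydroxyphenylpyruvic acid (first stereocenter).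
5. Ring order: the δ‑lactone is formed first (step 8) and is converted into the only ring of the target, the tetrahydropyran (steps 11–12).

Assumption: the SMILES is read as the (2R,4S,6S)‑2,6‑cis‑tetrahydropyran with the C4–OH trans to both ring substituents (axial) and a (1S) side‑chain carbinol syn to the ring oxygen.

## Route

**Step 1**
Reactants: 1, 4‑hydroxyphenylpyruvic acid
Product: 2, (S)‑2‑hydroxy‑3‑(4‑hydroxyphenyl)propanoic acid
Conditions: L‑lactate dehydrogenase (NADH‑dependent, L‑specific 2‑hydroxy‑acid dehydrogenase), cat. NAD+, formate dehydrogenase, HCO2Na, phosphate buffer pH 7.0, 30 °C, N2; acidify, extract with EtOAc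
Reagents that add atoms: none
Why: Enzymatic asymmetric reduction of the 2‑oxo acid, with hydride delivered from NADH to one carbonyl face and irreversible formate/CO2 cofactor recycling, sets the first stereocenter (side‑chain carbinol, S).

**Step 2**
Reactants: 2, (S)‑4‑hydroxyphenyllactic acid; 3, methanol
Product: 4, methyl (S)‑2‑hydroxy‑3‑(4‑hydroxyphenyl)propanoate
Conditions: SOCl2 (1.2 equiv), MeOH, 0 °C → rt
Reagents that add atoms: methanol, CO
Why: Fischer esterification under acid leaves the α‑stereocenter untouched.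

**Step 3**
Reactants: 4, methyl (S)‑2‑hydroxy‑3‑(4‑hydroxyphenyl)propanoate; 5, benzyl bromide
Product: 6, methyl (S)‑3‑[4‑(benzyloxy)phenyl]‑2‑hydroxypropanoate
Conditions: BnBr (1.1 equiv), K2CO3, DMF, rt
Reagents that add atoms: benzyl bromide, BrCc1ccccc1
Why: Williamson etherification is selective for the phenol because carbonate deprotonates neither the alcohol nor the α‑C–H.

**Step 4**
Reactants: 6, methyl (S)‑3‑[4‑(benzyloxy)phenyl]‑2‑hydroxypropanoate; 5, benzyl bromide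
Product: 7, methyl (S)‑2‑(benzyloxy)‑3‑[4‑(benzyloxy)phenyl]propanoate
Conditions: BnBr (2 equiv), Ag2O, cat. TBAI, CH2Cl2, 4 Å MS, rt, dark
Reagents that add atoms: benzyl bromide, BrCc1ccccc1
Why: Silver‑oxide‑mediated O‑benzylation is non‑basic, so the α‑hydroxy ester is alkylated without racemisation; the benzyl ether later serves as the chelating group.

**Step 5**
Reactants: 7, methyl (S)‑2‑(benzyloxy)‑3‑[4‑(benzyloxy)phenyl]propanoate
Product: 8, (S)‑2‑(benzyloxy)‑3‑[4‑(benzyloxy)phenyl]propanal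
Conditions: DIBAL‑H (1.1 equiv), CH2Cl2, −78 °C; MeOH quench, Rochelle salt; use crude at once
Reagents that add atoms: none
Why: Partial ester reduction stops at the aldehyde because the α‑alkoxy group stabilises the tetrahedral aluminium hemiacetal at −78 °C; no base is present to epimerise the product.

**Step 6**
Reactants: 8, (S)‑2‑(benzyloxy)‑3‑[4‑(benzyloxy)phenyl]propanal; 9, Chan's diene (1‑methoxy‑1,3‑bis(trimethylsilyloxy)buta‑1,3‑diene)
Product: 10, methyl (5S,6S)‑6‑(benzyloxy)‑7‑[4‑(benzyloxy)phenyl]‑5‑hydroxy‑3‑oxoheptanoate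
Conditions: TiCl4 (1.1 equiv), CH2Cl2, −78 °C, then 9 (1.5 equiv), −78 °C; aq. NaHCO3
Reagents that add atoms: Chan's diene, C=C(O[Si](C)(C)C)C=C(OC)O[Si](C)(C)C (supplies CH2C(=O)CH2CO2Me)
Why: Mukaiyama aldol under Cram‑chelate control, with Ti bridging C=O and OBn so the diene attacks the face bearing H, gives the 5,6‑syn adduct and sets C5 as S.

**Step 7**
Reactants: 10, methyl (5S,6S)‑6‑(benzyloxy)‑7‑[4‑(benzyloxy)phenyl]‑5‑hydroxy‑3‑oxoheptanoate
Product: 11, methyl (3R,5S,6S)‑6‑(benzyloxy)‑7‑[4‑(benzyloxy)phenyl]‑3,5‑dihydroxyheptanoate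
Conditions: Et2BOMe, THF/MeOH (4:1), −78 °C, then NaBH4; AcOH quench, MeOH azeotrope
Reagents that add atoms: none
Why: Narasaka–Prasad reduction, with external hydride adding axially to the six‑membered boron chelate, gives the syn‑1,3‑diol and sets C3 as R; the ester is inert at −78 °C.

**Step 8**
Reactants: 11, methyl (3R,5S,6S)‑6‑(benzyloxy)‑7‑[4‑(benzyloxy)phenyl]‑3,5‑dihydroxyheptanoate
Product: 12, (4R,6S)‑6‑{(1S)‑1‑(benzyloxy)‑2‑[4‑(benzyloxy)phenyl]ethyl}‑4‑hydroxytetrahydro‑2H‑pyran‑2‑one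
Conditions: PPTS (0.2 equiv), toluene, 70 °C
Reagents that add atoms: none
Why: Acid‑catalysed lactonisation through the C5–OH gives the six‑membered δ‑lactone (statin‑type, 4‑OH trans to the C6 substituent) with no stereocenter touched.

**Step 9**
Reactants: 12, the hydroxy lactone; 13, tert‑butyldimethylsilyl chloride
Product: 14, (4R,6S)‑6‑{(1S)‑1‑(benzyloxy)‑2‑[4‑(benzyloxy)phenyl]ethyl}‑4‑[(tert‑butyldimethylsilyl)oxy]tetrahydro‑2H‑pyran‑2‑one
Conditions: TBSCl, imidazole, DMF, rt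
Reagents that add atoms: TBSCl, CC(C)(C)[Si](C)(C)Cl
Why: Standard silylation masks the only free OH before the organolithium step; imidazole is too weak a base to cause β‑elimination.

**Step 10**
Reactants: 15, 4‑bromo‑2‑methoxyphenol; 5, benzyl bromide
Product: 16, 1‑(benzyloxy)‑4‑bromo‑2‑methoxybenzene
Conditions: BnBr, K2CO3, acetone, reflux
Reagents that add atoms: benzyl bromide, BrCc1ccccc1
Why: Williamson etherification protects the phenol so the bromide can be lithiated.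

**Step 11**
Reactants: 16, 1‑(benzyloxy)‑4‑bromo‑2‑methoxybenzene; 14, the TBS lactone
Product: 17, (4R,6S)‑2‑[4‑(benzyloxy)‑3‑methoxyphenyl]‑6‑{(1S)‑1‑(benzyloxy)‑2‑[4‑(benzyloxy)phenyl]ethyl}‑4‑[(tert‑butyldimethylsilyl)oxy]tetrahydro‑2H‑pyran‑2‑ol (lactol, anomeric mixture in equilibrium with the δ‑hydroxy aryl ketone; used crude)
Conditions: 16 (1.3 equiv), n‑BuLi, THF, −78 °C, 30 min; then 14, −78 °C, 1 h; NH4Cl quench at −78 °C
Reagents that add atoms: none beyond the two reactants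
Why: Br/Li exchange followed by 1,2‑addition of the aryllithium to the lactone gives a lithium lactolate that is stable at −78 °C, so the reaction stops at mono‑addition and forms the C1–aryl bond.

**Step 12**
Reactants: 17, the aryl lactol
Product: 18, (2R,4S,6S)‑2‑[4‑(benzyloxy)‑3‑methoxyphenyl]‑6‑{(1S)‑1‑(benzyloxy)‑2‑[4‑(benzyloxy)phenyl]ethyl}‑4‑[(tert‑butyldimethylsilyl)oxy]tetrahydro‑2H‑pyran
Conditions: Et3SiH (5 equiv), BF3·OEt2 (2.5 equiv), CH2Cl2/MeCN, −78 → −40 °C; cold NaHCO3 quench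
Reagents that add atoms: none
Why: Lewis acid ionises the lactol to an aryl‑stabilised oxocarbenium ion, and Et3SiH attacks axially on the half‑chair with the C6 side chain pseudo‑equatorial (C4–OTBS pseudo‑axial), giving the 2,6‑cis ring (C2 = R), which is also the thermodynamic isomer.

**Step 13**
Reactants: 18, the silyl‑protected tetrahydropyran
Product: 19, (2R,4S,6S)‑2‑[4‑(benzyloxy)‑3‑methoxyphenyl]‑6‑{(1S)‑1‑(benzyloxy)‑2‑[4‑(benzyloxy)phenyl]ethyl}tetrahydro‑2H‑pyran‑4‑ol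
Conditions: TBAF, THF, 0 °C → rt
Reagents that add atoms: none
Why: Fluoride desilylation frees the axial C4–OH while the phenols are still benzylated, so no phenoxide is formed next to the benzylic ring ether.

**Step 14**
Reactants: 19, the tri‑O‑benzyl tetrahydropyranol
Product: 20, rhoiptelol B, (2R,4S,6S)‑2‑(4‑hydroxy‑3‑methoxyphenyl)‑6‑[(1S)‑1‑hydroxy‑2‑(4‑hydroxyphenyl)ethyl]tetrahydro‑2H‑pyran‑4‑ol
Conditions: H2 (1 atm), 10% Pd/C, EtOAc (a little MeOH), rt, monitored closely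
Reagents that add atoms: none
Why: Neutral catalytic hydrogenolysis removes the two aryl benzyl ethers and the secondary benzyl ether faster than it cleaves the hindered cyclic 2‑aryl ether, and touches no stereocenter.

## Compound list

1 | 4‑hydroxyphenylpyruvic acid | O=C(O)C(=O)Cc1ccc(O)cc1 | starting material
2 | (S)‑2‑hydroxy‑3‑(4‑hydroxyphenyl)propanoic acid | OC(=O)[C@@H](O)Cc1ccc(O)cc1 | intermediate
3 | methanol | CO | starting material
4 | methyl (S)‑2‑hydroxy‑3‑(4‑hydroxyphenyl)propanoate | COC(=O)[C@@H](O)Cc1ccc(O)cc1 | intermediate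
5 | benzyl bromide | BrCc1ccccc1 | starting material
6 | methyl (S)‑3‑[4‑(benzyloxy)phenyl]‑2‑hydroxypropanoate | COC(=O)[C@@H](O)Cc1ccc(OCc2ccccc2)cc1 | intermediate
7 | methyl (S)‑2‑(benzyloxy)‑3‑[4‑(benzyloxy)phenyl]propanoate | COC(=O)[C@@H](OCc1ccccc1)Cc1ccc(OCc2ccccc2)cc1 | intermediate
8 | (S)‑2‑(benzyloxy)‑3‑[4‑(benzyloxy)phenyl]propanal | O=C[C@@H](OCc1ccccc1)Cc1ccc(OCc2ccccc2)cc1 | intermediate
9 | Chan's diene, 1‑methoxy‑1,3‑bis(trimethylsilyloxy)buta‑1,3‑diene | C=C(O[Si](C)(C)C)C=C(OC)O[Si](C)(C)C | starting material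
10 | methyl (5S,6S)‑6‑(benzyloxy)‑7‑[4‑(benzyloxy)phenyl]‑5‑hydroxy‑3‑oxoheptanoate | COC(=O)CC(=O)C[C@@H]([C@@H](OCc1ccccc1)Cc1ccc(OCc2ccccc2)cc1)O | intermediate
11 | methyl (3R,5S,6S)‑6‑(benzyloxy)‑7‑[4‑(benzyloxy)phenyl]‑3,5‑dihydroxyheptanoate | COC(=O)C[C@H](O)C[C@@H]([C@@H](OCc1ccccc1)Cc1ccc(OCc2ccccc2)cc1)O | intermediate
12 | (4R,6S)‑6‑{(1S)‑1‑(benzyloxy)‑2‑[4‑(benzyloxy)phenyl]ethyl}‑4‑hydroxytetrahydro‑2H‑pyran‑2‑one | O=C1C[C@H](O)C[C@@H]([C@@H](OCc2ccccc2)Cc2ccc(OCc3ccccc3)cc2)O1 | intermediate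
13 | tert‑butyldimethylsilyl chloride | CC(C)(C)[Si](C)(C)Cl | starting material
14 | (4R,6S)‑6‑{(1S)‑1‑(benzyloxy)‑2‑[4‑(benzyloxy)phenyl]ethyl}‑4‑[(tert‑butyldimethylsilyl)oxy]tetrahydro‑2H‑pyran‑2‑one | O=C1C[C@H](O[Si](C)(C)C(C)(C)C)C[C@@H]([C@@H](OCc2ccccc2)Cc2ccc(OCc3ccccc3)cc2)O1 | intermediate
15 | 4‑bromo‑2‑methoxyphenol | COc1cc(Br)ccc1O | starting material
16 | 1‑(benzyloxy)‑4‑bromo‑2‑methoxybenzene | COc1cc(Br)ccc1OCc1ccccc1 | intermediate
17 | (4R,6S)‑2‑[4‑(benzyloxy)‑3‑methoxyphenyl]‑6‑{(1S)‑1‑(benzyloxy)‑2‑[4‑(benzyloxy)phenyl]ethyl}‑4‑(TBS‑oxy)tetrahydro‑2H‑pyran‑2‑ol (anomeric mixture) | COc1cc(C2(O)C[C@H](O[Si](C)(C)C(C)(C)C)C[C@@H]([C@@H](OCc3ccccc3)Cc3ccc(OCc4ccccc4)cc3)O2)ccc1OCc1ccccc1 | intermediate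
18 | (2R,4S,6S)‑2‑[4‑(benzyloxy)‑3‑methoxyphenyl]‑6‑{(1S)‑1‑(benzyloxy)‑2‑[4‑(benzyloxy)phenyl]ethyl}‑4‑(TBS‑oxy)tetrahydro‑2H‑pyran | COc1cc([C@H]2C[C@H](O[Si](C)(C)C(C)(C)C)C[C@@H]([C@@H](OCc3ccccc3)Cc3ccc(OCc4ccccc4)cc3)O2)ccc1OCc1ccccc1 | intermediate
19 | (2R,4S,6S)‑2‑[4‑(benzyloxy)‑3‑methoxyphenyl]‑6‑{(1S)‑1‑(benzyloxy)‑2‑[4‑(benzyloxy)phenyl]ethyl}tetrahydro‑2H‑pyran‑4‑ol | COc1cc([C@H]2C[C@H](O)C[C@@H]([C@@H](OCc3ccccc3)Cc3ccc(OCc4ccccc4)cc3)O2)ccc1OCc1ccccc1 | intermediate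
20 | rhoiptelol B | COc1cc([C@H]2C[C@H](O)C[C@@H]([C@@H](O)Cc3ccc(O)cc3)O2)ccc1O | target

## Summary

Total steps: 14. Longest linear sequence: 13 (steps 1–9 and 11–14, from 4‑hydroxyphenylpyruvic acid); step 10 is a one‑step side branch.

Three steps most likely to fail, with fallbacks:

1. **Step 11, aryllithium addition to the β‑silyloxy δ‑lactone** (risk: enolisation and β‑elimination of OTBS, or over‑addition). Fallback: build the ring by oxa‑Michael instead. A TiCl4 chelation‑controlled Mukaiyama aldol of aldehyde 8 with the TMS enol ether of (E)‑4‑[4‑(benzyloxy)‑3‑methoxyphenyl]but‑3‑en‑2‑one gives a δ‑hydroxy aryl enone. Thermodynamic 6‑endo oxa‑Michael cyclisation gives the 2,6‑cis‑tetrahydropyran‑4‑one, and L‑Selectride (equatorial attack) gives the axial alcohol 19.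

2. **Step 6, chelation‑controlled Chan's‑diene aldol** (risk: aldehyde epimerisation, eroded dr, TiCl4 damage). Fallback: Keck chelation‑controlled allylation of 8 (allylSnBu3, MgBr2·OEt2) to the syn homoallylic alcohol, then acryloylation and ring‑closing metathesis to the 5,6‑dihydropyran‑2‑one. Nucleophilic epoxidation (H2O2/NaOH, anti to the C6 substituent) and selenide‑mediated reductive opening then give lactone 12.

3. **Step 14, final hydrogenolysis** (risk: cleavage of the electron‑rich benzylic ring C–O bond while the secondary benzyl ether is removed). Fallback: change the protecting‑group plan. Hydrogenolyse all benzyl groups at lactone 12, before any benzylic ring ether exists, and re‑protect as the tris‑TBS ether. Couple with the aryllithium from TBS‑protected 4‑bromo‑2‑methoxyphenol, reduce as in step 12, and finish with a single buffered fluoride (TBAF/AcOH) global desilylation.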